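**Retrosynthetic overview**
1. Target 18 ⇐ dibenzyl ether 17 ⇐ isoflavone 14: the C3 stereocentre comes from reduction of the isoflavone C2=C3 bond (the isoflavone-reductase step), done as Ru transfer hydrogenation with dynamic kinetic resolution, then re-oxidation at C4.
2. Dimethylpyran ring of 14 ⇐ 5'-prenyl catechol 11 by oxidative cyclisation (catechol → o-quinone → o-quinone methide → oxa-6π), as a prenylated isoflavone is turned into its chromene in the plant.
3. 11 ⇐ aryl bromide 9 + prenylstannane 10 (Stille).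
4. Pyranone ring of 9 ⇐ 2'-hydroxychalcone 7 by oxidative 1,2-aryl shift and ring closure (the isoflavone-synthase step); 7 ⇐ acetophenone 3 + aldehyde 6.
5. Ring order: rings A and B are bought, ring C is formed first, the dimethylpyran ring second, and the stereocentre is set after both.

Assumption: the SMILES descriptor corresponds to (3S) (priorities C4 > C2 > aryl > H); 3-bromo-4,5-dihydroxybenzaldehyde and tributyl(prenyl)stannane are bought.

**Route**

Step 1
Reactants: 1 2,4,6-trihydroxyacetophenone; 2 benzyl bromide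
Product: 3 1-[2,4-bis(benzyloxy)-6-hydroxyphenyl]ethan-1-one
Conditions: BnBr (2.1 equiv), K2CO3, DMF, 0 °C → rt
Reagents that add atoms: benzyl bromide (2), BrCc1ccccc1
Why: Williamson etherification in which the 4-OH and one ortho-OH are benzylated while the last ortho-OH stays locked in the hydrogen bond to the acetyl C=O, so alkylation stops at the dibenzyl ether.

Step 2
Reactants: 4 3-bromo-4,5-dihydroxybenzaldehyde; 5 chloromethyl methyl ether
Product: 6 3-bromo-4,5-bis(methoxymethoxy)benzaldehyde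
Conditions: MOMCl (3 equiv), i-Pr2NEt, CH2Cl2, 0 °C → rt
Reagents that add atoms: chloromethyl methyl ether (5), COCCl
Why: O-alkylation of both phenols with the α-chloro ether (MOM protection) gives acid-labile acetals that leave the aldehyde and the aryl bromide untouched.

Step 3
Reactants: 3 1-[2,4-bis(benzyloxy)-6-hydroxyphenyl]ethan-1-one; 6 3-bromo-4,5-bis(methoxymethoxy)benzaldehyde
Product: 7 (E)-1-[2,4-bis(benzyloxy)-6-hydroxyphenyl]-3-[3-bromo-4,5-bis(methoxymethoxy)phenyl]prop-2-en-1-one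
Conditions: KOH (50% aq), EtOH/THF, rt; AcOH to pH 5
Reagents that add atoms: none
Why: Claisen–Schmidt condensation of the acetophenone enolate with the non-enolisable aldehyde, with E1cB dehydration giving only the (E)-enone; benzyl ethers, MOM ethers and ArBr are stable to hydroxide.

Step 4
Reactants: 7 (E)-1-[2,4-bis(benzyloxy)-6-hydroxyphenyl]-3-[3-bromo-4,5-bis(methoxymethoxy)phenyl]prop-2-en-1-one
Product: 9 5,7-bis(benzyloxy)-3-(3-bromo-4,5-dihydroxyphenyl)-4H-chromen-4-one, via dimethyl acetal 8 (not isolated)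
Conditions: Tl(NO3)3·3H2O (1.2 equiv), MeOH/CH(OMe)3, rt; then 10% HCl, MeOH, 60 °C
Reagents that add atoms: none
Why: Thallium(III)-mediated oxidative rearrangement of a 2'-hydroxychalcone, in which methoxythallation of the enone and a 1,2-shift of the B-ring aryl from Cβ to Cα give acetal 8 (both OMe from methanol, lost again), after which acid closes the pyranone ring through the free 2'-OH and cleaves the MOM but not the benzyl ethers.

Step 5
Reactants: 9 5,7-bis(benzyloxy)-3-(3-bromo-4,5-dihydroxyphenyl)-4H-chromen-4-one; 10 tributyl(3-methylbut-2-en-1-yl)stannane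
Product: 11 5,7-bis(benzyloxy)-3-[3,4-dihydroxy-5-(3-methylbut-2-en-1-yl)phenyl]-4H-chromen-4-one
Conditions: 10 (1.5 equiv), Pd(PPh3)4 (10 mol%), DMF, 100 °C, degassed
Reagents that add atoms: tributyl(3-methylbut-2-en-1-yl)stannane (10), CC(C)=CC[Sn](CCCC)(CCCC)CCCC
Why: Stille cross-coupling, in which the prenylstannane couples mainly at its α-carbon to give the linear 3-methylbut-2-enyl arene under neutral conditions that tolerate the free catechol.

Step 6
Reactants: 11 5,7-bis(benzyloxy)-3-[3,4-dihydroxy-5-(3-methylbut-2-en-1-yl)phenyl]-4H-chromen-4-one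
Product: 14 5,7-bis(benzyloxy)-3-(8-hydroxy-2,2-dimethyl-2H-chromen-6-yl)-4H-chromen-4-one, via o-quinone 12 (not isolated), via o-quinone methide 13 (not isolated)
Conditions: DDQ (1.05 equiv), 1,4-dioxane, rt → 50 °C
Reagents that add atoms: none
Why: Proposed new method: DDQ oxidises the catechol to o-quinone 12, the doubly activated benzylic/allylic CH2 tautomerises to hydroxy-o-quinone methide 13, and oxa-6π electrocyclisation re-aromatises the ring and closes the 2,2-dimethyl-2H-chromene on the 4'-oxygen with the 3'-OH left free; the closest known reactions are the DDQ cyclisation of o-prenylphenols to chromenes and the prenylquinone-to-chromenol isomerisation (ubiquinone to ubichromenol).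

Step 7
Reactants: 14 5,7-bis(benzyloxy)-3-(8-hydroxy-2,2-dimethyl-2H-chromen-6-yl)-4H-chromen-4-one
Product: 16 (3S,4S)-5,7-bis(benzyloxy)-3-(8-hydroxy-2,2-dimethyl-2H-chromen-6-yl)-3,4-dihydro-2H-chromen-4-ol, via racemic isoflavanone 15 (not isolated)
Conditions: RuCl[(S,S)-TsDPEN](p-cymene) (5 mol%), HCO2H/Et3N (1:1), EtOAc, 40 °C
Reagents that add atoms: none
Why: Noyori–Ikariya asymmetric transfer hydrogenation with dynamic kinetic resolution, in which Ru–H first reduces the chromone C2=C3 bond to the base-labile racemic ketone 15 and the (S,S)-catalyst then reduces only its (3S)-enantiomer, anti to the 3-aryl group, to the cis-(3S,4S)-alcohol while Et3N keeps 15 racemising; the non-polarised chromene C=C is not reduced.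

Step 8
Reactants: 16 (3S,4S)-5,7-bis(benzyloxy)-3-(8-hydroxy-2,2-dimethyl-2H-chromen-6-yl)-3,4-dihydro-2H-chromen-4-ol
Product: 17 (3S)-5,7-bis(benzyloxy)-3-(8-hydroxy-2,2-dimethyl-2H-chromen-6-yl)-2,3-dihydro-4H-chromen-4-one
Conditions: activated MnO2 (15 equiv), CH2Cl2, rt
Reagents that add atoms: none
Why: Chemoselective MnO2 oxidation of the electron-rich benzylic alcohol under neutral heterogeneous conditions removes the C4 stereocentre and, with no acid or base present, leaves the enolisable (3S) centre intact.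

Step 9
Reactants: 17 (3S)-5,7-bis(benzyloxy)-3-(8-hydroxy-2,2-dimethyl-2H-chromen-6-yl)-2,3-dihydro-4H-chromen-4-one
Product: 18 (3S)-5,7-dihydroxy-3-(8-hydroxy-2,2-dimethyl-2H-chromen-6-yl)-2,3-dihydro-4H-chromen-4-one
Conditions: BCl3 (6 equiv), C6HMe5 (8 equiv), CH2Cl2, −78 °C; MeOH quench
Reagents that add atoms: none
Why: Lewis-acid debenzylation of aryl benzyl ethers with pentamethylbenzene as non-basic benzyl-cation scavenger, run base-free at −78 °C so that the C3 stereocentre does not enolise and the chromene is spared.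

**Compound list**
1 | 2,4,6-trihydroxyacetophenone | CC(=O)c1c(O)cc(O)cc1O | starting material
2 | benzyl bromide | BrCc1ccccc1 | starting material
3 | 1-[2,4-bis(benzyloxy)-6-hydroxyphenyl]ethan-1-one | CC(=O)c1c(O)cc(OCc2ccccc2)cc1OCc1ccccc1 | intermediate
4 | 3-bromo-4,5-dihydroxybenzaldehyde | O=Cc1cc(O)c(O)c(Br)c1 | starting material
5 | chloromethyl methyl ether | COCCl | starting material
6 | 3-bromo-4,5-bis(methoxymethoxy)benzaldehyde | O=Cc1cc(OCOC)c(OCOC)c(Br)c1 | intermediate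
7 | (E)-1-[2,4-bis(benzyloxy)-6-hydroxyphenyl]-3-[3-bromo-4,5-bis(methoxymethoxy)phenyl]prop-2-en-1-one | O=C(/C=C/c1cc(OCOC)c(OCOC)c(Br)c1)c1c(O)cc(OCc2ccccc2)cc1OCc1ccccc1 | intermediate
8 | 1-[2,4-bis(benzyloxy)-6-hydroxyphenyl]-2-[3-bromo-4,5-bis(methoxymethoxy)phenyl]-3,3-dimethoxypropan-1-one (racemic, not isolated) | COC(OC)C(c1cc(OCOC)c(OCOC)c(Br)c1)C(=O)c1c(O)cc(OCc2ccccc2)cc1OCc1ccccc1 | intermediate
9 | 5,7-bis(benzyloxy)-3-(3-bromo-4,5-dihydroxyphenyl)-4H-chromen-4-one | O=c1c(-c2cc(O)c(O)c(Br)c2)coc2cc(OCc3ccccc3)cc(OCc3ccccc3)c12 | intermediate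
10 | tributyl(3-methylbut-2-en-1-yl)stannane | CC(C)=CC[Sn](CCCC)(CCCC)CCCC | starting material
11 | 5,7-bis(benzyloxy)-3-[3,4-dihydroxy-5-(3-methylbut-2-en-1-yl)phenyl]-4H-chromen-4-one (5,7-di-O-benzylglycyrrhisoflavone) | CC(C)=CCc1cc(-c2coc3cc(OCc4ccccc4)cc(OCc4ccccc4)c3c2=O)cc(O)c1O | intermediate
12 | 5,7-bis(benzyloxy)-3-[5-(3-methylbut-2-en-1-yl)-3,4-dioxocyclohexa-1,5-dien-1-yl]-4H-chromen-4-one (o-quinone, not isolated) | CC(C)=CCC1=CC(c2coc3cc(OCc4ccccc4)cc(OCc4ccccc4)c3c2=O)=CC(=O)C1=O | intermediate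
13 | 5,7-bis(benzyloxy)-3-[(5Z)-3-hydroxy-5-(3-methylbut-2-en-1-ylidene)-4-oxocyclohexa-1,2-dien-1-yl]-4H-chromen-4-one (o-quinone methide, not isolated) | CC(C)=C/C=C1/C=C(c2coc3cc(OCc4ccccc4)cc(OCc4ccccc4)c3c2=O)C=C(O)C1=O | intermediate
14 | 5,7-bis(benzyloxy)-3-(8-hydroxy-2,2-dimethyl-2H-chromen-6-yl)-4H-chromen-4-one (5,7-di-O-benzylsemilicoisoflavone B) | CC1(C)C=Cc2cc(-c3coc4cc(OCc5ccccc5)cc(OCc5ccccc5)c4c3=O)cc(O)c2O1 | intermediate
15 | 5,7-bis(benzyloxy)-3-(8-hydroxy-2,2-dimethyl-2H-chromen-6-yl)-2,3-dihydro-4H-chromen-4-one (racemic, not isolated) | CC1(C)C=Cc2cc(C3COc4cc(OCc5ccccc5)cc(OCc5ccccc5)c4C3=O)cc(O)c2O1 | intermediate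
16 | (3S,4S)-5,7-bis(benzyloxy)-3-(8-hydroxy-2,2-dimethyl-2H-chromen-6-yl)-3,4-dihydro-2H-chromen-4-ol (cis) | CC1(C)C=Cc2cc([C@H]3COc4cc(OCc5ccccc5)cc(OCc5ccccc5)c4[C@H]3O)cc(O)c2O1 | intermediate
17 | (3S)-5,7-bis(benzyloxy)-3-(8-hydroxy-2,2-dimethyl-2H-chromen-6-yl)-2,3-dihydro-4H-chromen-4-one | CC1(C)C=Cc2cc([C@H]3COc4cc(OCc5ccccc5)cc(OCc5ccccc5)c4C3=O)cc(O)c2O1 | intermediate
18 | (3S)-5,7-dihydroxy-3-(8-hydroxy-2,2-dimethyl-2H-chromen-6-yl)-2,3-dihydro-4H-chromen-4-one | CC1(C)C=Cc2cc([C@H]3COc4cc(O)cc(O)c4C3=O)cc(O)c2O1 | target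

**Totals**
Total steps: 9. Longest linear sequence: 8 (step 1 or step 2, then steps 3–9).

**Steps most likely to fail, with fallbacks**

Step 6 is the least precedented step: the o-quinone 12 may dimerise or add nucleophiles faster than it tautomerises. The fallback sets out from 9 and comes back at 14, bypassing 11, and reaches the same quinone methide without an oxidant. Heck coupling of 9 with 2-methylbut-3-en-2-ol (Pd(OAc)2, P(o-tol)3, Et3N, DMF, 100 °C) gives 5,7-bis(benzyloxy)-3-{3,4-dihydroxy-5-[(E)-3-hydroxy-3-methylbut-1-en-1-yl]phenyl}-4H-chromen-4-one F1. Warming F1 with PPTS in toluene ionises the tertiary allylic alcohol to quinone methide 13, which closes to 14.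

Step 4 may fail because the B ring carries a bromine and a twisted para-oxygen, which lowers its migratory aptitude, so thallium may instead give aurone or flavone products. The fallback sets out from 7 and comes back at 9, and replaces the aryl shift by an epoxide/1,2-acyl shift in which the aroyl group migrates. MOMCl/NaH on 7 caps the 2'-OH and gives (E)-1-[2,4-bis(benzyloxy)-6-(methoxymethoxy)phenyl]-3-[3-bromo-4,5-bis(methoxymethoxy)phenyl]prop-2-en-1-one F2. Weitz–Scheffer epoxidation (H2O2, NaOH, MeOH/THF) gives the racemic trans-epoxide [2,4-bis(benzyloxy)-6-(methoxymethoxy)phenyl]{3-[3-bromo-4,5-bis(methoxymethoxy)phenyl]oxiran-2-yl}methanone F3. BF3·OEt2 (CH2Cl2, 0 °C) opens the benzylic C–O bond with acyl migration to 3-[2,4-bis(benzyloxy)-6-(methoxymethoxy)phenyl]-2-[3-bromo-4,5-bis(methoxymethoxy)phenyl]-3-oxopropanal F4. Then 10% HCl/MeOH removes the three MOM groups and cyclodehydrates F4 to 9.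

Step 9 may fail because BCl3 can ionise the tertiary allylic C–O bond of the chromene or enolise the finished ketone through a boron chelate. The fallback sets out from 9 and comes back at 18; it removes the benzyl groups before the chromene and the stereocentre exist and finishes on silyl ethers. BCl3/C6HMe5 on 9 gives 3-(3-bromo-4,5-dihydroxyphenyl)-5,7-dihydroxy-4H-chromen-4-one F5. Stille coupling with 10 gives glycyrrhisoflavone F6, and DDQ as in step 6 gives semilicoisoflavone B F7. TBSOTf/2,6-lutidine gives 5,7-bis(tert-butyldimethylsilyloxy)-3-[8-(tert-butyldimethylsilyloxy)-2,2-dimethyl-2H-chromen-6-yl]-4H-chromen-4-one F8. The same (S,S)-Ru transfer hydrogenation gives the (3S,4S)-cis-alcohol F9, Dess–Martin periodinane (NaHCO3, CH2Cl2) gives the (3S)-ketone F10, and HF·pyridine (THF, 0 °C) removes the silyl groups to give 18.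

**Further compounds**
F1 | step 6 | 5,7-bis(benzyloxy)-3-{3,4-dihydroxy-5-[(E)-3-hydroxy-3-methylbut-1-en-1-yl]phenyl}-4H-chromen-4-one | CC(C)(O)/C=C/c1cc(-c2coc3cc(OCc4ccccc4)cc(OCc4ccccc4)c3c2=O)cc(O)c1O
F2 | step 4 | (E)-1-[2,4-bis(benzyloxy)-6-(methoxymethoxy)phenyl]-3-[3-bromo-4,5-bis(methoxymethoxy)phenyl]prop-2-en-1-one | O=C(/C=C/c1cc(OCOC)c(OCOC)c(Br)c1)c1c(OCOC)cc(OCc2ccccc2)cc1OCc1ccccc1
F3 | step 4 | [2,4-bis(benzyloxy)-6-(methoxymethoxy)phenyl]{3-[3-bromo-4,5-bis(methoxymethoxy)phenyl]oxiran-2-yl}methanone (trans, racemic; one enantiomer drawn) | O=C([C@@H]1O[C@H]1c1cc(OCOC)c(OCOC)c(Br)c1)c1c(OCOC)cc(OCc2ccccc2)cc1OCc1ccccc1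
F4 | step 4 | 3-[2,4-bis(benzyloxy)-6-(methoxymethoxy)phenyl]-2-[3-bromo-4,5-bis(methoxymethoxy)phenyl]-3-oxopropanal (racemic, largely enolised) | O=CC(c1cc(OCOC)c(OCOC)c(Br)c1)C(=O)c1c(OCOC)cc(OCc2ccccc2)cc1OCc1ccccc1
F5 | step 9 | 3-(3-bromo-4,5-dihydroxyphenyl)-5,7-dihydroxy-4H-chromen-4-one | O=c1c(-c2cc(O)c(O)c(Br)c2)coc2cc(O)cc(O)c12
F6 | step 9 | glycyrrhisoflavone, 3-[3,4-dihydroxy-5-(3-methylbut-2-en-1-yl)phenyl]-5,7-dihydroxy-4H-chromen-4-one | CC(C)=CCc1cc(-c2coc3cc(O)cc(O)c3c2=O)cc(O)c1O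
F7 | step 9 | semilicoisoflavone B, 5,7-dihydroxy-3-(8-hydroxy-2,2-dimethyl-2H-chromen-6-yl)-4H-chromen-4-one | CC1(C)C=Cc2cc(-c3coc4cc(O)cc(O)c4c3=O)cc(O)c2O1
F8 | step 9 | 5,7-bis(tert-butyldimethylsilyloxy)-3-[8-(tert-butyldimethylsilyloxy)-2,2-dimethyl-2H-chromen-6-yl]-4H-chromen-4-one | CC1(C)C=Cc2cc(-c3coc4cc(O[Si](C)(C)C(C)(C)C)cc(O[Si](C)(C)C(C)(C)C)c4c3=O)cc(O[Si](C)(C)C(C)(C)C)c2O1
F9 | step 9 | (3S,4S)-5,7-bis(tert-butyldimethylsilyloxy)-3-[8-(tert-butyldimethylsilyloxy)-2,2-dimethyl-2H-chromen-6-yl]-3,4-dihydro-2H-chromen-4-ol | CC1(C)C=Cc2cc([C@H]3COc4cc(O[Si](C)(C)C(C)(C)C)cc(O[Si](C)(C)C(C)(C)C)c4[C@H]3O)cc(O[Si](C)(C)C(C)(C)C)c2O1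
F10 | step 9 | (3S)-5,7-bis(tert-butyldimethylsilyloxy)-3-[8-(tert-butyldimethylsilyloxy)-2,2-dimethyl-2H-chromen-6-yl]-2,3-dihydro-4H-chromen-4-one | CC1(C)C=Cc2cc([C@H]3COc4cc(O[Si](C)(C)C(C)(C)C)cc(O[Si](C)(C)C(C)(C)C)c4C3=O)cc(O[Si](C)(C)C(C)(C)C)c2O1
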